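Numbering used throughout: C1 ketone, C2=C3 (E)-olefin, C4 (Me), C5 (OH), C6 (lactone O), C7 (ring fusion), C8 (angelate), C9 H2, C10 (Me, OAc), C11=C13 exocyclic methylene, C12 lactone carbonyl.
Enabling feature: the C1 ketone conjugated to the C2=C3 olefin inside the ten-membered carbocycle is a dehydrated β-ketol, the retron of a 2-isoxazoline bridging C1 and C3. After removal of the esters and C13, the retrosynthesis cuts C1–C2 (with O–C3), then C4–C5, C7–C8 and C8–C9.
Forward: the γ-lactone is present from the start as a butenolide. The chain is joined C8–C9 (dithiane/epoxide), C7–C8 (conjugate addition) and C4–C5 (crotylboration). An intramolecular nitrile oxide cycloaddition then closes the isoxazoline and the ten-membered ring together, followed by methylenation, N–O cleavage, dehydration and the acylations.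
Stereochemistry: C6 from (S)-5-(hydroxymethyl)furan-2(5H)-one, C10 from (R)-2-methylglycidol, C7 by addition anti to the C6 substituent, C8 by Felkin–Anh reduction, C4/C5 by catalyst-controlled anti-crotylboration, angelate geometry from angelic acid.

Key step: step 16

Remark: the C3 configuration created in step 16 is destroyed in step 19; compounds 25–31 are drawn as the (3S) epimer, and either epimer or their mixture would be carried on.
Remark: (R)-2-methylglycidol and the (S)-butenolide are taken as enantiopure commercial materials; where a Conditions line ends with H2O or AcOH, that is the quench of the anionic intermediate.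

Step 1
Reactants: 1 (R)-2-methylglycidol
Product: 2 (S)-2-{[(4-methoxybenzyl)oxy]methyl}-2-methyloxirane
Conditions: NaH, 4-methoxybenzyl chloride, n-Bu4NI (cat.), THF/DMF, 0 °C → rt
Reagents that add atoms: 4-methoxybenzyl chloride, COc1ccc(CCl)cc1
Why: Williamson etherification of the sodium alkoxide with the benzylic chloride leaves the quaternary epoxide carbon untouched (a Payne shift would only regenerate the same enantiomer), so C10 enters with the configuration of the purchased epoxy alcohol.

Step 2
Reactants: 3 1,3-dithiane; 2 (S)-2-{[(4-methoxybenzyl)oxy]methyl}-2-methyloxirane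
Product: 5 (S)-1-(1,3-dithian-2-yl)-3-[(4-methoxybenzyl)oxy]-2-methylpropan-2-ol, via 2-lithio-1,3-dithiane 4 (not isolated)
Conditions: n-BuLi, THF, −30 °C; then 2, −30 °C → rt; H2O
Reagents that add atoms: none
Why: Corey–Seebach alkylation in which the sulfur-stabilised carbanion opens the 2,2-disubstituted epoxide by SN2 attack at its unhindered CH2 terminus, forming C8–C9 without touching the C10 stereocentre.

Step 3
Reactants: 5 (S)-1-(1,3-dithian-2-yl)-3-[(4-methoxybenzyl)oxy]-2-methylpropan-2-ol
Product: 6 triethylsilyl ether of 5 (C10-OTES dithiane)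
Conditions: Et3SiOTf, 2,6-lutidine, CH2Cl2, 0 °C
Reagents that add atoms: triethylsilyl trifluoromethanesulfonate, CC[Si](CC)(CC)OS(=O)(=O)C(F)(F)F
Why: Standard silylation of a tertiary alcohol with a silyl triflate and 2,6-lutidine, which masks the hydroxyl in a form that survives the later lithiation.

Step 4
Reactants: 7 (S)-5-(hydroxymethyl)furan-2(5H)-one
Product: 8 (S)-5-{[(tert-butyldiphenylsilyl)oxy]methyl}furan-2(5H)-one
Conditions: t-BuPh2SiCl, imidazole, DMF, 0 °C → rt
Reagents that add atoms: tert-butyl(chloro)diphenylsilane, CC(C)(C)[Si](Cl)(c1ccccc1)c1ccccc1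
Why: Routine silylation of the primary alcohol with the bulky chlorosilane and imidazole, giving a C6 substituent large enough to shield one face of the butenolide.

Step 5
Reactants: 6 C10-OTES dithiane; 8 (S)-5-{[(tert-butyldiphenylsilyl)oxy]methyl}furan-2(5H)-one
Product: 10 C6/C7-trans butanolide carrying the 2-alkyl-1,3-dithian-2-yl group (C8) on C7 (10-OTES; 1-OPMB; 5-OTBDPS), via 2-lithiodithiane 9 (not isolated)
Conditions: t-BuLi, THF/HMPA (10:1), −78 °C; then 8, −78 °C; AcOH
Reagents that add atoms: none
Why: Michael addition of a 2-lithio-2-alkyl-1,3-dithiane to a γ-substituted butenolide is an established route to trans-4,5-disubstituted butanolides; HMPA gives the solvent-separated ion pair that adds in the conjugate sense (and keeps the silyl group on oxygen), and the CH2OTBDPS group forces attack on the opposite face, which sets C7 trans to C6.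

Step 6
Reactants: 10 dithiane butanolide
Product: 11 C8 ketone (4-acyl butanolide; 10-OTES; 1-OPMB; 5-OTBDPS)
Conditions: MeI, CaCO3, MeCN/H2O (9:1), 45 °C
Reagents that add atoms: water, O
Why: S-Methylation and hydrolysis of the dithiane under CaCO3 buffering is a neutral carbonyl unmasking that spares the PMB ether, both silyl ethers and the 4-acyl butanolide, whose C7 enolate could otherwise expel the lactone carboxylate.

Step 7
Reactants: 11 C8 ketone
Product: 12 C8 alcohol (C8 configured as in the target; 10-OTES)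
Conditions: LiBH(s-Bu)3, THF, −78 °C; AcOH, −78 °C
Reagents that add atoms: none
Why: Felkin–Anh-controlled reduction by the bulky borohydride, in which hydride approaches anti to the C7–C6 bond and past the C7 hydrogen, should set the C8 carbinol centre as in the target, while −78 °C and the cold acidic quench keep the lactone from being reduced or migrating to O8.

Step 8
Reactants: 12 C8 alcohol
Product: 14 C8/C10 acetonide (1-OPMB; 5-OTBDPS), via C8/C10 diol 13 (not isolated)
Conditions: camphor-10-sulfonic acid (cat.), MeOH, 0 °C → rt; then 2,2-dimethoxypropane, camphor-10-sulfonic acid (cat.), acetone, rt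
Reagents that add atoms: 2,2-dimethoxypropane, COC(C)(C)OC
Why: Acid-catalysed methanolysis of the tertiary triethylsilyl ether followed by transacetalisation with 2,2-dimethoxypropane gives the six-membered acetonide of the 1,3-diol, which holds C7 and C1 cis on the dioxane and blocks migration of the lactone to O8; no stereocentre is formed.

Step 9
Reactants: 14 C8/C10 acetonide
Product: 15 C5 primary alcohol
Conditions: n-Bu4NF, AcOH, THF, 0 °C → rt
Reagents that add atoms: none
Why: Fluoride-mediated cleavage of the primary silyl ether, buffered with acetic acid so that the lactone does not migrate and the acetonide and PMB ether remain.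

Step 10
Reactants: 15 C5 primary alcohol
Product: 16 C5 aldehyde
Conditions: Dess–Martin periodinane, CH2Cl2, 0 °C → rt
Reagents that add atoms: none
Why: Dess–Martin oxidation is neutral to weakly acidic, so the α-acyloxy aldehyde forms without epimerisation at C6 and is used crude.

Step 11
Reactants: 16 C5 aldehyde; 17 (E)-crotylboronic acid pinacol ester
Product: 18 homoallylic alcohol (C4 methyl and C5 hydroxyl anti; C5 and C6 oxygens syn; C2=C3 vinyl terminus)
Conditions: (S)-3,3'-bis(2,4,6-triisopropylphenyl)-1,1'-binaphthyl-2,2'-diyl hydrogen phosphate (5 mol %), 4 Å MS, toluene, −30 °C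
Reagents that add atoms: none
Why: Chiral phosphoric acid-catalysed crotylboration through a closed chair transition state, in which the (E)-boronate fixes the C4/C5 anti relationship and the (S)-configured acid, hydrogen-bonded to the boronate oxygen and the formyl hydrogen, directs the crotyl group to the si face of the aldehyde to give the 5,6-syn adduct, the weak intrinsic facial bias of α-oxygenated aldehydes toward (E)-crotylboronates being overridden by the catalyst.

Step 12
Reactants: 18 homoallylic alcohol
Product: 19 C5 TBS ether (1-OPMB)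
Conditions: t-BuMe2SiOTf, 2,6-lutidine, CH2Cl2, −78 → 0 °C
Reagents that add atoms: tert-butyldimethylsilyl trifluoromethanesulfonate, CC(C)(C)[Si](C)(C)OS(=O)(=O)C(F)(F)F
Why: Silylation of the hindered secondary alcohol with the silyl triflate and 2,6-lutidine is standard and leaves the acetonide intact.

Step 13
Reactants: 19 C5 TBS ether
Product: 20 C1 primary alcohol
Conditions: 2,3-dichloro-5,6-dicyano-1,4-benzoquinone (DDQ), CH2Cl2/pH 7 buffer, 0 °C → rt
Reagents that add atoms: none
Why: Oxidative PMB ether cleavage by DDQ in wet dichloromethane proceeds through the benzylic oxocarbenium ion and spares the isolated terminal olefin, the silyl ether, the acetonide and the lactone.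

Step 14
Reactants: 20 C1 primary alcohol
Product: 21 C1 aldehyde
Conditions: Dess–Martin periodinane, CH2Cl2, rt
Reagents that add atoms: none
Why: Dess–Martin oxidation of the neopentyl-type primary alcohol gives an aldehyde that cannot epimerise because C10 is quaternary.

Step 15
Reactants: 21 C1 aldehyde
Product: 22 C1 aldoxime (C4 vinyl terminus; trans lactone; C8/C10 acetonide; 5-OTBS)
Conditions: NH2OH·HCl, pyridine, EtOH, rt
Reagents that add atoms: hydroxylamine hydrochloride, NO.Cl
Why: Oxime condensation of the aldehyde with hydroxylamine under pyridine buffering is much faster than attack on the γ-lactone, and the oxime geometry is irrelevant to the next step.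

Step 16
Reactants: 22 C1 aldoxime
Product: 25 bridged isoxazoline in the ten-membered carbocycle (C1=N; O on C3; new bonds C1–C2 and O–C3), via hydroximoyl chloride 23 (not isolated), via nitrile oxide 24 (not isolated)
Conditions: N-chlorosuccinimide, pyridine (cat.), CHCl3, rt; then syringe-pump addition to Et3N, CH2Cl2 (final 1 mM), 40 °C
Reagents that add atoms: none
Why: Chlorination of the aldoxime and slow dehydrochlorination generate the nitrile oxide, which adds to the terminal olefin in a concerted, asynchronous (3+2) cycloaddition with its carbon bonding to the CH2 terminus (C2) and its oxygen to C3; the closest known reaction type is the intramolecular nitrile oxide–olefin cycloaddition that gives bridged isoxazolines in medium and large rings, ten members lying at the small end of that range. The five-membered isoxazoline arises from the cycloaddition itself, and the ten-membered carbocycle closes through the new C1–C2 bond in the bridged (endo) mode, both olefin carbons ending inside the carbocycle. The one new stereocentre, C3, is set by which olefin face the dipole reaches, which the adjacent C4 methyl centre and the conformation of the forming ring decide, and its configuration is not needed because step 19 removes it. The step must deliver bridged regiochemistry and ring closure ahead of dimerisation: the first follows from the normal orientation of nitrile oxides toward monosubstituted olefins and from the fact that the fused alternative would need a nine-membered ring, the second from the hindered nitrile oxide on quaternary C10 (slow to form the furoxan), its slow generation at high dilution, and the trans-lactone and cis-acetonide that restrict the chain between C6 and C10.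

Step 17
Reactants: 25 bridged isoxazoline
Product: 29 α-methylene lactone isoxazoline, via lithium enolate 26 (not isolated), via Mannich base 27 (not isolated), via methiodide 28 (not isolated)
Conditions: LiN(SiMe3)2, THF, −78 °C; Me2N=CH2 I (Eschenmoser's salt), −78 → 0 °C; then MeI, THF, rt; then aq NaHCO3, CH2Cl2
Reagents that add atoms: Eschenmoser's salt (N,N-dimethylmethyleneiminium iodide), C=[N+](C)C.[I-]
Why: Mannich-type α-methylenation in which LiN(SiMe3)2 deprotonates only the lactone α-carbon (the isoxazoline C2 hydrogens are far less acidic and the ketone is still masked, so no transannular aldol or Michael path exists), Eschenmoser's salt aminomethylates the enolate anti to the C8 branch, and quaternisation followed by bicarbonate-induced loss of trimethylamine gives the exocyclic olefin, which removes the transient C11 centre again.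

Step 18
Reactants: 29 α-methylene lactone isoxazoline
Product: 30 C3-hydroxy C1-ketone (β-ketol)
Conditions: Mo(CO)6, MeCN/H2O (15:1), 80 °C
Reagents that add atoms: water, O
Why: Reductive N–O cleavage of the 2-isoxazoline by Mo(CO)6 in wet acetonitrile with hydrolysis of the β-hydroxy imine is a standard unmasking of the β-ketol that, unlike hydrogenolysis, tolerates olefins including the exo-methylene lactone, and it leaves C3 as a carbinol that is removed next.

Step 19
Reactants: 30 C3-hydroxy C1-ketone
Product: 32 (E)-enone (C1 ketone; C2=C3; C8/C10 acetonide; 5-OTBS; α-methylene lactone), via C3 mesylate 31 (not isolated)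
Conditions: MsCl, Et3N, CH2Cl2, 0 °C → rt
Reagents that add atoms: none
Why: Mesylation and E1cB elimination through the C1 enolate, which can form only toward C2 because C10 is quaternary, gives the conjugated enone and erases C3, the (E) geometry being the one expected for a trans-lactone-fused ten-membered ring of this type but the point to verify.

Step 20
Reactants: 32 (E)-enone acetonide
Product: 33 C8,C10 diol
Conditions: AcOH/H2O (4:1), 40 °C
Reagents that add atoms: none
Why: Mild aqueous acetic acid hydrolyses the acetonide of the 1,3-diol while the hindered secondary silyl ether, the enone and the α-methylene lactone persist.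

Step 21
Reactants: 33 C8,C10 diol
Product: 34 C8 angelate (10-OH free)
Conditions: angelic acid, 2,4,6-trichlorobenzoyl chloride, Et3N, toluene, rt; then 33, 80 °C
Reagents that add atoms: angelic acid [(Z)-2-methylbut-2-enoic acid], C/C=C(/C)C(=O)O
Why: Esterification through the mixed 2,4,6-trichlorobenzoic anhydride without a nucleophilic catalyst (Yamaguchi-type conditions) acylates the secondary C8 hydroxyl in preference to the tertiary C10 hydroxyl and avoids the Z-to-E isomerisation of the angeloyl group that acylpyridinium intermediates promote.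

Step 22
Reactants: 34 C8 angelate
Product: 35 C10 acetate (5-O-TBS ether of the target)
Conditions: Ac2O, 4-(dimethylamino)pyridine (cat.), Et3N, CH2Cl2, rt → 40 °C
Reagents that add atoms: acetic anhydride, CC(=O)OC(C)=O
Why: 4-(Dimethylamino)pyridine-catalysed acetylation of the remaining tertiary α-ketol hydroxyl is standard and does not isomerise the preformed angelate.

Step 23
Reactants: 35 C10 acetate
Product: 36 CNP0259154.2 (target)
Conditions: HF·pyridine, pyridine, THF, 0 °C → rt
Reagents that add atoms: none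
Why: Desilylation with buffered HF·pyridine is mildly acidic, so neither acyl migration nor conjugate addition to the enone or methylene lactone occurs, and it releases the C5 hydroxyl of the target.

Compound list
1 | (R)-2-methylglycidol [(2R)-(2-methyloxiran-2-yl)methanol] | C[C@@]1(CO)CO1 | starting material
2 | (S)-2-{[(4-methoxybenzyl)oxy]methyl}-2-methyloxirane | C[C@@]1(COCc2ccc(OC)cc2)CO1 | intermediate
3 | 1,3-dithiane | C1CSCSC1 | starting material
4 | 2-lithio-1,3-dithiane | [Li]C1SCCCS1 | intermediate
5 | (S)-1-(1,3-dithian-2-yl)-3-[(4-methoxybenzyl)oxy]-2-methylpropan-2-ol | COc1ccc(COC[C@@](C)(O)CC2SCCCS2)cc1 | intermediate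
6 | triethylsilyl ether of 5 (C10-OTES dithiane) | COc1ccc(COC[C@@](C)(O[Si](CC)(CC)CC)CC2SCCCS2)cc1 | intermediate
7 | (S)-5-(hydroxymethyl)furan-2(5H)-one | O=C1C=C[C@@H](CO)O1 | starting material
8 | (S)-5-{[(tert-butyldiphenylsilyl)oxy]methyl}furan-2(5H)-one | O=C1C=C[C@@H](CO[Si](c2ccccc2)(c2ccccc2)C(C)(C)C)O1 | intermediate
9 | 2-lithio derivative of 6 | COc1ccc(COC[C@@](C)(O[Si](CC)(CC)CC)CC2([Li])SCCCS2)cc1 | intermediate
10 | C6/C7-trans butanolide with the dithiane (C8) on C7; 10-OTES, 1-OPMB, 5-OTBDPS | COc1ccc(COC[C@@](C)(O[Si](CC)(CC)CC)CC2(SCCCS2)[C@H]3CC(=O)O[C@@H]3CO[Si](c4ccccc4)(c4ccccc4)C(C)(C)C)cc1 | intermediate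
11 | C8 ketone (4-acyl butanolide) | COc1ccc(COC[C@@](C)(O[Si](CC)(CC)CC)CC(=O)[C@H]2CC(=O)O[C@@H]2CO[Si](c3ccccc3)(c3ccccc3)C(C)(C)C)cc1 | intermediate
12 | C8 alcohol, 10-OTES | COc1ccc(COC[C@@](C)(O[Si](CC)(CC)CC)C[C@@H](O)[C@H]2CC(=O)O[C@@H]2CO[Si](c3ccccc3)(c3ccccc3)C(C)(C)C)cc1 | intermediate
13 | C8,C10 diol | COc1ccc(COC[C@@](C)(O)C[C@@H](O)[C@H]2CC(=O)O[C@@H]2CO[Si](c3ccccc3)(c3ccccc3)C(C)(C)C)cc1 | intermediate
14 | C8/C10 acetonide, 1-OPMB, 5-OTBDPS | COc1ccc(COC[C@@](C)(OC2(C)C)C[C@@H](O2)[C@H]3CC(=O)O[C@@H]3CO[Si](c4ccccc4)(c4ccccc4)C(C)(C)C)cc1 | intermediate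
15 | C5 primary alcohol | COc1ccc(COC[C@@](C)(OC2(C)C)C[C@@H](O2)[C@H]3CC(=O)O[C@@H]3CO)cc1 | intermediate
16 | C5 aldehyde | COc1ccc(COC[C@@](C)(OC2(C)C)C[C@@H](O2)[C@H]3CC(=O)O[C@@H]3C=O)cc1 | intermediate
17 | (E)-crotylboronic acid pinacol ester | C/C=C/CB1OC(C)(C)C(C)(C)O1 | starting material
18 | homoallylic alcohol (4,5-anti; 5,6-syn) | COc1ccc(COC[C@@](C)(OC2(C)C)C[C@@H](O2)[C@H]3CC(=O)O[C@@H]3[C@@H](O)[C@@H](C)C=C)cc1 | intermediate
19 | C5 TBS ether, 1-OPMB | COc1ccc(COC[C@@](C)(OC2(C)C)C[C@@H](O2)[C@H]3CC(=O)O[C@@H]3[C@@H](O[Si](C)(C)C(C)(C)C)[C@@H](C)C=C)cc1 | intermediate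
20 | C1 primary alcohol | OC[C@@](C)(OC1(C)C)C[C@@H](O1)[C@H]2CC(=O)O[C@@H]2[C@@H](O[Si](C)(C)C(C)(C)C)[C@@H](C)C=C | intermediate
21 | C1 aldehyde | O=C[C@@](C)(OC1(C)C)C[C@@H](O1)[C@H]2CC(=O)O[C@@H]2[C@@H](O[Si](C)(C)C(C)(C)C)[C@@H](C)C=C | intermediate
22 | C1 aldoxime (cycloaddition precursor) | O/N=C/[C@@](C)(OC1(C)C)C[C@@H](O1)[C@H]2CC(=O)O[C@@H]2[C@@H](O[Si](C)(C)C(C)(C)C)[C@@H](C)C=C | intermediate
23 | C1 hydroximoyl chloride | O/N=C(\Cl)[C@@](C)(OC1(C)C)C[C@@H](O1)[C@H]2CC(=O)O[C@@H]2[C@@H](O[Si](C)(C)C(C)(C)C)[C@@H](C)C=C | intermediate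
24 | C1 nitrile oxide | [O-][N+]#C[C@@](C)(OC1(C)C)C[C@@H](O1)[C@H]2CC(=O)O[C@@H]2[C@@H](O[Si](C)(C)C(C)(C)C)[C@@H](C)C=C | intermediate
25 | bridged isoxazoline in the ten-membered ring, (3S) epimer drawn | C[C@H]1[C@@H]2CC(=NO2)[C@@](C)(OC3(C)C)C[C@@H](O3)[C@H]4CC(=O)O[C@@H]4[C@H]1O[Si](C)(C)C(C)(C)C | intermediate
26 | lithium enolate of the lactone of 25 | C[C@H]1[C@@H]2CC(=NO2)[C@@](C)(OC3(C)C)C[C@@H](O3)[C@H]4C=C(O[Li])O[C@@H]4[C@H]1O[Si](C)(C)C(C)(C)C | intermediate
27 | C11 (dimethylamino)methyl lactone (Mannich base, CH2NMe2 trans to C8) | C[C@H]1[C@@H]2CC(=NO2)[C@@](C)(OC3(C)C)C[C@@H](O3)[C@H]4[C@H](CN(C)C)C(=O)O[C@@H]4[C@H]1O[Si](C)(C)C(C)(C)C | intermediate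
28 | C11 (trimethylammonio)methyl lactone iodide | C[C@H]1[C@@H]2CC(=NO2)[C@@](C)(OC3(C)C)C[C@@H](O3)[C@H]4[C@H](C[N+](C)(C)C)C(=O)O[C@@H]4[C@H]1O[Si](C)(C)C(C)(C)C.[I-] | intermediate
29 | α-methylene lactone isoxazoline | C[C@H]1[C@@H]2CC(=NO2)[C@@](C)(OC3(C)C)C[C@@H](O3)[C@H]4C(=C)C(=O)O[C@@H]4[C@H]1O[Si](C)(C)C(C)(C)C | intermediate
30 | C3-hydroxy C1-ketone (β-ketol) | C[C@H]1[C@@H](O)CC(=O)[C@@](C)(OC2(C)C)C[C@@H](O2)[C@H]3C(=C)C(=O)O[C@@H]3[C@H]1O[Si](C)(C)C(C)(C)C | intermediate
31 | C3 mesylate | C[C@H]1[C@@H](OS(C)(=O)=O)CC(=O)[C@@](C)(OC2(C)C)C[C@@H](O2)[C@H]3C(=C)C(=O)O[C@@H]3[C@H]1O[Si](C)(C)C(C)(C)C | intermediate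
32 | (E)-enone, C8/C10 acetonide, 5-OTBS | C[C@H]1/C=C/C(=O)[C@@](C)(OC2(C)C)C[C@@H](O2)[C@H]3C(=C)C(=O)O[C@@H]3[C@H]1O[Si](C)(C)C(C)(C)C | intermediate
33 | C8,C10 diol, 5-OTBS | C[C@H]1/C=C/C(=O)[C@@](C)(O)C[C@@H](O)[C@H]2C(=C)C(=O)O[C@@H]2[C@H]1O[Si](C)(C)C(C)(C)C | intermediate
34 | C8 angelate, 10-OH, 5-OTBS | C[C@H]1/C=C/C(=O)[C@@](C)(O)C[C@@H](OC(=O)/C(C)=C\C)[C@H]2C(=C)C(=O)O[C@@H]2[C@H]1O[Si](C)(C)C(C)(C)C | intermediate
35 | C10 acetate, C8 angelate, 5-OTBS | C[C@H]1/C=C/C(=O)[C@@](C)(OC(C)=O)C[C@@H](OC(=O)/C(C)=C\C)[C@H]2C(=C)C(=O)O[C@@H]2[C@H]1O[Si](C)(C)C(C)(C)C | intermediate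
36 | CNP0259154.2 | C=C1C(=O)O[C@@H]2[C@@H](O)[C@@H](C)/C=C/C(=O)[C@@](C)(OC(C)=O)C[C@@H](OC(=O)/C(C)=C\C)[C@@H]12 | target

Total step count: 23. Longest linear sequence: 22 steps (from 1 through steps 1–3 and 5–23).

Steps most likely to fail

1. Step 16. Process at risk: the nitrile oxide is consumed by dimerisation to the furoxan or by oligomerisation, because the strained ten-membered transition state is reached too slowly. The fallback sets out from 19 and returns at 32; it closes the same C1–C2 bond by a different reaction and fixes the C2=C3 geometry before ring closure. Lemieux–Johnson cleavage of the vinyl group (OsO4 cat., NaIO4, 2,6-lutidine, dioxane/H2O) would give the C3 aldehyde F1. Takai olefination (CrCl2, CHI3, THF) would convert it to the (E)-vinyl iodide F2. DDQ would free the C1 alcohol F3, and Dess–Martin oxidation would give the iodo aldehyde F4. Nozaki–Hiyama–Kishi cyclisation (CrCl2, NiCl2 cat., DMSO/THF, high dilution) would then give the ten-membered (E)-allylic alcohol F5 as C1 epimers. With 2.2 equiv of LiN(SiMe3)2 the dilithio alkoxide–enolate F6 would be aminomethylated by Eschenmoser's salt to the Mannich base F7, which via the methiodide F8 and NaHCO3 would give the α-methylene lactone alcohol F9. Dess–Martin oxidation of the allylic alcohol would give 32.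

2. Step 19. Process at risk: elimination through the enolate delivers the (Z)-olefin, or the base triggers retro-aldol opening of the ring. The fallback sets out from 30 and returns at 32, replacing the base-mediated E1cB path by a thermal intramolecular syn-elimination under neutral conditions. Burgess reagent in benzene at rt to 50 °C would convert the C3 hydroxyl into the sulfamate salt F10, which loses the sulfamate through a cyclic syn pathway, the mode that in medium rings characteristically gives trans olefins, to afford 32. Should the geometry still be wrong, the sequence described under step 16 bypasses this step as well.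

3. Step 5. Process at risk: the hindered, hard dithiane anion attacks the lactone carbonyl or abstracts the C6 proton of the butenolide in place of conjugate addition. The fallback sets out from 2 and returns at 11, exchanging the dithiane for the softer bis(phenylsulfanyl)methyl carbanion. LiCH(SPh)2 (from bis(phenylsulfanyl)methane and n-BuLi, THF) would open epoxide 2 to the tertiary alcohol F11, and Et3SiOTf/2,6-lutidine would give the silyl ether F12. n-BuLi/TMEDA in THF at −78 °C would generate the lithio derivative F13, which should add in the conjugate sense to butenolide 8 without HMPA to give the trans adduct F14. Hg(ClO4)2/CaCO3 in aqueous THF would unmask ketone 11.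

Further compounds
F1 | step 16 | C3 aldehyde from cleavage of the vinyl group of 19 | COc1ccc(COC[C@@](C)(OC2(C)C)C[C@@H](O2)[C@H]3CC(=O)O[C@@H]3[C@@H](O[Si](C)(C)C(C)(C)C)[C@@H](C)C=O)cc1
F2 | step 16 | (E)-vinyl iodide, 1-OPMB | COc1ccc(COC[C@@](C)(OC2(C)C)C[C@@H](O2)[C@H]3CC(=O)O[C@@H]3[C@@H](O[Si](C)(C)C(C)(C)C)[C@@H](C)/C=C/I)cc1
F3 | step 16 | (E)-vinyl iodide C1 alcohol | OC[C@@](C)(OC1(C)C)C[C@@H](O1)[C@H]2CC(=O)O[C@@H]2[C@@H](O[Si](C)(C)C(C)(C)C)[C@@H](C)/C=C/I
F4 | step 16 | (E)-vinyl iodide C1 aldehyde | O=C[C@@](C)(OC1(C)C)C[C@@H](O1)[C@H]2CC(=O)O[C@@H]2[C@@H](O[Si](C)(C)C(C)(C)C)[C@@H](C)/C=C/I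
F5 | step 16 | ten-membered (E)-allylic alcohol, C1 epimers | C[C@H]1/C=C/C(O)[C@@](C)(OC2(C)C)C[C@@H](O2)[C@H]3CC(=O)O[C@@H]3[C@H]1O[Si](C)(C)C(C)(C)C
F6 | step 16 | dilithio alkoxide–enolate of F5 | C[C@H]1/C=C/C(O[Li])[C@@](C)(OC2(C)C)C[C@@H](O2)[C@H]3C=C(O[Li])O[C@@H]3[C@H]1O[Si](C)(C)C(C)(C)C
F7 | step 16 | Mannich base of F5 (C11 CH2NMe2) | C[C@H]1/C=C/C(O)[C@@](C)(OC2(C)C)C[C@@H](O2)[C@H]3[C@H](CN(C)C)C(=O)O[C@@H]3[C@H]1O[Si](C)(C)C(C)(C)C
F8 | step 16 | methiodide of F7 | C[C@H]1/C=C/C(O)[C@@](C)(OC2(C)C)C[C@@H](O2)[C@H]3[C@H](C[N+](C)(C)C)C(=O)O[C@@H]3[C@H]1O[Si](C)(C)C(C)(C)C.[I-]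
F9 | step 16 | α-methylene lactone allylic alcohol | C[C@H]1/C=C/C(O)[C@@](C)(OC2(C)C)C[C@@H](O2)[C@H]3C(=C)C(=O)O[C@@H]3[C@H]1O[Si](C)(C)C(C)(C)C
F10 | step 19 | C3 (methoxycarbonyl)sulfamate of 30, triethylammonium salt | C[C@H]1[C@@H](OS(=O)(=O)[N-]C(=O)OC)CC(=O)[C@@](C)(OC2(C)C)C[C@@H](O2)[C@H]3C(=C)C(=O)O[C@@H]3[C@H]1O[Si](C)(C)C(C)(C)C.CC[NH+](CC)CC
F11 | step 5 | (S)-4,4-bis(phenylsulfanyl)-1-[(4-methoxybenzyl)oxy]-2-methylbutan-2-ol | COc1ccc(COC[C@@](C)(O)CC(Sc2ccccc2)Sc2ccccc2)cc1
F12 | step 5 | triethylsilyl ether of F11 | COc1ccc(COC[C@@](C)(O[Si](CC)(CC)CC)CC(Sc2ccccc2)Sc2ccccc2)cc1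
F13 | step 5 | lithio derivative of F12 | COc1ccc(COC[C@@](C)(O[Si](CC)(CC)CC)CC([Li])(Sc2ccccc2)Sc2ccccc2)cc1
F14 | step 5 | C6/C7-trans butanolide with the bis(phenylsulfanyl) carbon (C8) on C7 | COc1ccc(COC[C@@](C)(O[Si](CC)(CC)CC)CC(Sc2ccccc2)(Sc2ccccc2)[C@H]3CC(=O)O[C@@H]3CO[Si](c4ccccc4)(c4ccccc4)C(C)(C)C)cc1
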